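Ring A and ring B of this ent-labdane are cut together at C1–C2 and C5–C10, which turns the decalin into an open-chain 1,7,9-decatriene. Ring A carries the pattern of a Diels–Alder adduct. The C2 carbinol and the C4 carboxyl map onto a 1-alkoxy-3-carbomethoxy diene (C2=C3–C4=C5). The C10 methyl and the C1 methylene map onto an isopropenyl group. One thermal intramolecular cycloaddition closes both rings and sets C2, C5 and the quaternary C10 from the single stereocentre C9. C9 is bought with (R)-limonene, together with the isopropenyl dienophile and the C11–C13/C16 side-chain carbons. C4 follows by substrate-controlled enolate methylation.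

Key step: step 11

Remark on the chemistry: labdane numbering (C1–C20) is used for all intermediates, including the open-chain ones. The target SMILES corresponds to the (2R,4R,5S,9R,10S,13E) isomer (ent-labdane series), with C20, the C19 carboxyl and the C2 hydroxyl all axial on one face.

Step 1
Reactants: 1 (R)-(+)-limonene
Product: 3 (3R)-6-oxo-3-(prop-1-en-2-yl)heptanal, via ring ozonide 2 (not isolated)
Conditions: O3 (1.0 equiv), CH2Cl2, −78 °C; then Me2S, −78 °C → rt
Reagents that add atoms: ozone [O-][O+]=O
Why: Ozonolysis with reductive work-up; the trisubstituted ring alkene is more electron-rich than the 1,1-disubstituted isopropenyl group and should be cleaved first, and the stereocentre (later C9) is not touched.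

Step 2
Reactants: 3 (3R)-6-oxo-3-(prop-1-en-2-yl)heptanal
Product: 4 (3S)-2-methylidene-6-oxo-3-(prop-1-en-2-yl)heptanal
Conditions: 37% aq. HCHO, pyrrolidine (10 mol%), propionic acid (10 mol%), i-PrOH, 45 °C
Reagents that add atoms: formaldehyde C=O
Why: Organocatalytic Mannich condensation–elimination (α-methylenation of an aldehyde); only the aldehyde forms the enamine, formaldehyde is by far the best electrophile present so the intramolecular aldol onto the methyl ketone should be outrun, and C9 keeps its configuration because it sits on the α-carbon of the new enal and is not vinylogously acidic.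

Step 3
Reactants: 4 (3S)-2-methylidene-6-oxo-3-(prop-1-en-2-yl)heptanal
Product: 5 (5S)-5-(3-hydroxyprop-1-en-2-yl)-6-methylhept-6-en-2-one
Conditions: LiAlH(O-t-Bu)3 (1.05 equiv), THF, −78 °C
Reagents that add atoms: none
Why: Chemoselective 1,2-reduction; the bulky, attenuated hydride should reduce the aldehyde much faster than the methyl ketone at low temperature.

Step 4
Reactants: 5 (5S)-5-(3-hydroxyprop-1-en-2-yl)-6-methylhept-6-en-2-one
Product: 6 (3S)-4-methyl-2-methylidene-3-[2-(2-methyl-1,3-dioxolan-2-yl)ethyl]pent-4-en-1-ol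
Conditions: HOCH2CH2OH, PPTS (cat.), benzene, reflux, Dean–Stark
Reagents that add atoms: ethylene glycol OCCO
Why: Ketalisation under weakly acidic conditions that should not isomerise the skipped diene; it masks the C13 ketone against the bases used in steps 7 and 13.

Step 5
Reactants: 6 (3S)-4-methyl-2-methylidene-3-[2-(2-methyl-1,3-dioxolan-2-yl)ethyl]pent-4-en-1-ol
Product: 8 (5S)-6-methyl-4-methylidene-5-[2-(2-methyl-1,3-dioxolan-2-yl)ethyl]hept-6-enal, via allyl vinyl ether 7 (not isolated)
Conditions: n-BuOCH=CH2 (excess), Pd(OCOCF3)2 (cat.), 4,7-diphenyl-1,10-phenanthroline (cat.), Et3N (cat.), 75 °C; concentrate; xylenes, 140 °C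
Reagents that add atoms: n-butyl vinyl ether C=COCCCC
Why: Vinyl transfer catalysed by divalent palladium followed by an aliphatic Claisen rearrangement; both termini of the 2-substituted allyl unit are CH2, so the [3,3] shift regenerates the C8=C17 methylidene while adding C6 and the C5 aldehyde.

Step 6
Reactants: 9 methyl 2-[bis(2,2,2-trifluoroethoxy)phosphoryl]acetate
Product: 10 methyl 2-bromo-2-[bis(2,2,2-trifluoroethoxy)phosphoryl]acetate (racemic)
Conditions: NaH (1.0 equiv), THF, 0 °C; Br2 (1.0 equiv), −78 → 0 °C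
Reagents that add atoms: bromine BrBr
Why: Electrophilic α-bromination of the stabilised phosphonate carbanion, a standard entry to halophosphonoacetates.

Step 7
Reactants: 8 (5S)-6-methyl-4-methylidene-5-[2-(2-methyl-1,3-dioxolan-2-yl)ethyl]hept-6-enal; 10 methyl 2-bromo-2-[bis(2,2,2-trifluoroethoxy)phosphoryl]acetate
Product: 11 methyl (2E,7S)-2-bromo-8-methyl-6-methylidene-7-[2-(2-methyl-1,3-dioxolan-2-yl)ethyl]nona-2,8-dienoate
Conditions: t-BuOK, 18-crown-6, THF, −78 °C
Reagents that add atoms: none
Why: Horner–Wadsworth–Emmons olefination in its Still–Gennari variant; the electron-poor phosphonate makes the kinetic addition irreversible and should place the C6 chain cis to the ester (E-α-bromoacrylate), the geometry the diene needs.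

Step 8
Reactants: 12 4-methoxybenzyl alcohol; 13 trichloroethylene
Product: 15 ethynyl 4-methoxybenzyl ether, via dichlorovinyl ether 14 (not isolated)
Conditions: KH, THF, 0 °C; 13, −50 °C → rt; n-BuLi (2.3 equiv), −78 → −40 °C; MeOH quench; keep below 25 °C
Reagents that add atoms: none
Why: Standard ynol ether synthesis: addition–elimination of the alkoxide on trichloroethylene, then dehydrochlorination and chlorine–lithium exchange with butyllithium, then protonation of the acetylide.

Step 9
Reactants: 15 ethynyl 4-methoxybenzyl ether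
Product: 16 (E)-2-[2-(4-methoxybenzyloxy)ethenyl]-4,4,5,5-tetramethyl-1,3,2-dioxaborolane
Conditions: pinacolborane, Cp2ZrHCl (cat.), Et3N (cat.), CH2Cl2, 0 → 20 °C
Reagents that add atoms: pinacolborane [H]B1OC(C)(C)C(C)(C)O1
Why: Zirconocene-catalysed syn-hydroboration of a terminal alkoxyalkyne; boron goes to the terminal carbon and syn addition fixes the E enol ether.

Step 10
Reactants: 11 methyl (2E,7S)-2-bromo-8-methyl-6-methylidene-7-[2-(2-methyl-1,3-dioxolan-2-yl)ethyl]nona-2,8-dienoate; 16 (E)-2-[2-(4-methoxybenzyloxy)ethenyl]-4,4,5,5-tetramethyl-1,3,2-dioxaborolane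
Product: 17 methyl (2Z,7S)-2-[(E)-2-(4-methoxybenzyloxy)ethenyl]-8-methyl-6-methylidene-7-[2-(2-methyl-1,3-dioxolan-2-yl)ethyl]nona-2,8-dienoate
Conditions: Pd(PPh3)4 (cat.), K3PO4, THF/H2O, 50 °C
Reagents that add atoms: none
Why: Suzuki–Miyaura alkenyl–alkenyl coupling, which proceeds with retention at both partners, so the diene has C6 and the ether oxygen both on its outside positions.

Step 11
Reactants: 17 methyl (2Z,7S)-2-[(E)-2-(4-methoxybenzyloxy)ethenyl]-8-methyl-6-methylidene-7-[2-(2-methyl-1,3-dioxolan-2-yl)ethyl]nona-2,8-dienoate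
Product: 18 methyl (2R,5S,9R,10S)-2-(4-methoxybenzyloxy)-13,13-(ethylenedioxy)-14,15,18-trinorlabda-3,8(17)-dien-19-oate (trans-fused; C2–O cis to C20)
Conditions: PhMe (0.005 M), BHT (cat.), sealed tube, 180 °C
Reagents that add atoms: none
Why: Concerted, asynchronous [4π+2π] cycloaddition (thermal type 1 intramolecular Diels–Alder reaction of a 1,7,9-decatriene): the isopropenyl C10=C1 adds suprafacially across the s-cis diene C2=C3–C4=C5, so C1–C2 and C5–C10 form together and the new alkene is C3=C4. Ring B (C5–C10) closes through the four-carbon tether C6–C9 in a chair-like fold, and ring A (C1–C5, C10) is the boat-like six-membered cycloaddition array itself. C5 and C10: the trans fusion comes from the fold with the C20 methyl endo and the tether exo, which the C4 ester enforces as a built-in steric directing group on the diene carbon next to the tether, a known control element, because the cis-fused fold suffers allylic 1,3-strain between this ester and the C6–C7 bond. C2: the E enol ether holds the oxygen outside, so suprafaciality places C2–O cis to C5–C6 and, in the trans-fused fold, 1,3-diaxial to C20. Absolute sense: the limonene-derived C9 keeps its C11 chain equatorial on the chair-like tether (the sp2 C8 removes one 1,3-diaxial contact with C20), which selects one face of both partners. Chemoselectivity rests on tether length, since C8=C17 is only two atoms from C5 and cannot span the diene, and the ester lowers the diene LUMO toward the unactivated 1,1-dialkyl alkene.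

Step 12
Reactants: 18 Diels–Alder adduct (enoate)
Product: 19 saturated ester: methyl 2-(4-methoxybenzyloxy)-13,13-(ethylenedioxy)-14,15,18-trinorlabd-8(17)-en-19-oate (C2, C5, C9, C10 as in 18; C4 epimers)
Conditions: Cu(OAc)2 (cat.), 1,2-bis(diphenylphosphino)benzene (cat.), Me(EtO)2SiH, t-BuOH, PhMe, rt
Reagents that add atoms: none
Why: Copper hydride conjugate reduction; the ligated monovalent copper hydride delivers hydride only to the β-carbon C3 of the polarised enoate and leaves the C8=C17 alkene and the allylic ether alone, and the new C4 centre may form as a mixture because it is planarised again in step 13.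

Step 13
Reactants: 19 saturated ester (C4 epimers)
Product: 20 methyl (2R,4R,5S,9R,10S)-2-(4-methoxybenzyloxy)-13,13-(ethylenedioxy)-14,15-dinorlabd-8(17)-en-19-oate (axial ester, equatorial C18 methyl)
Conditions: LDA, THF, −78 → 0 °C; MeI, DMPU, −78 °C → rt
Reagents that add atoms: iodomethane CI
Why: Ester enolate alkylation; the exocyclic enolate is shielded on one face by the axial C20 methyl and the axial C2 ether, so iodomethane should enter equatorially from the opposite face and leave the ester axial (4R).

Step 14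
Reactants: 20 quaternary ester ketal
Product: 21 methyl (2R,4R,5S,9R,10S)-2-(4-methoxybenzyloxy)-13-oxo-14,15-dinorlabd-8(17)-en-19-oate
Conditions: 1 M HCl, THF, rt
Reagents that add atoms: water O
Why: Acid-catalysed ketal hydrolysis under conditions that should leave the benzyl-type ether, the hindered ester and the exocyclic alkene intact.

Step 15
Reactants: 21 methyl ketone
Product: 22 dimethyl (2R,4R,5S,9R,10S,13E)-2-(4-methoxybenzyloxy)labda-8(17),13-diene-15,19-dioate
Conditions: (MeO)2P(O)CH2CO2Me, NaH, THF, 0 → 50 °C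
Reagents that add atoms: trimethyl phosphonoacetate COC(=O)CP(=O)(OC)OC
Why: Horner–Wadsworth–Emmons olefination of a methyl ketone; reversible addition of the stabilised phosphonate favours the E-enoate with the larger C12 chain trans to the ester, and any Z isomer is removed by chromatography.

Step 16
Reactants: 22 protected diester
Product: 23 dimethyl (2R,4R,5S,9R,10S,13E)-2-hydroxylabda-8(17),13-diene-15,19-dioate
Conditions: DDQ, CH2Cl2/pH 7 buffer, 0 °C → rt
Reagents that add atoms: none
Why: Oxidative cleavage of the 4-methoxybenzyl ether by hydride abstraction at the electron-rich benzylic position, which spares the unactivated alkene and the enoate and does not touch C2.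

Step 17
Reactants: 23 hydroxy diester
Product: 25 (2R,4R,5S,9R,10S,13E)-2-hydroxylabda-8(17),13-diene-15,19-dioic acid (target), via lactone acid 24 (not isolated)
Conditions: LiOH, THF/MeOH/H2O, 60 °C; then 1 M HCl to pH 4, 0 °C
Reagents that add atoms: lithium hydroxide [Li+].[OH-]
Why: Saponification with a neighbouring-group relay; the C15 ester is hydrolysed directly, whereas the axial C2 alkoxide, 1,3-diaxial to the neopentyl C19 ester, should first close the strained lactone 24 that hydroxide opens readily, and cold acidification only to pH 4 avoids relactonisation.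

Compound list
1 | (R)-(+)-limonene | CC1=CC[C@@H](CC1)C(C)=C | starting material
2 | limonene ring ozonide (7,8,9-trioxabicyclo[4.2.1]nonane; new centres undefined) | CC12CC[C@@H](C(C)=C)CC(OO1)O2 | intermediate
3 | (3R)-6-oxo-3-(prop-1-en-2-yl)heptanal | C=C(C)[C@@H](CC=O)CCC(C)=O | intermediate
4 | (3S)-2-methylidene-6-oxo-3-(prop-1-en-2-yl)heptanal | C=C(C)[C@@H](C(=C)C=O)CCC(C)=O | intermediate
5 | (5S)-5-(3-hydroxyprop-1-en-2-yl)-6-methylhept-6-en-2-one | C=C(C)[C@@H](C(=C)CO)CCC(C)=O | intermediate
6 | (3S)-4-methyl-2-methylidene-3-[2-(2-methyl-1,3-dioxolan-2-yl)ethyl]pent-4-en-1-ol | C=C(C)[C@@H](C(=C)CO)CCC1(C)OCCO1 | intermediate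
7 | vinyl ether of 6 | C=C(C)[C@@H](C(=C)COC=C)CCC1(C)OCCO1 | intermediate
8 | (5S)-6-methyl-4-methylidene-5-[2-(2-methyl-1,3-dioxolan-2-yl)ethyl]hept-6-enal | C=C(C)[C@@H](C(=C)CCC=O)CCC1(C)OCCO1 | intermediate
9 | methyl 2-[bis(2,2,2-trifluoroethoxy)phosphoryl]acetate | COC(=O)CP(=O)(OCC(F)(F)F)OCC(F)(F)F | starting material
10 | methyl 2-bromo-2-[bis(2,2,2-trifluoroethoxy)phosphoryl]acetate (racemic) | COC(=O)C(Br)P(=O)(OCC(F)(F)F)OCC(F)(F)F | intermediate
11 | methyl (2E,7S)-2-bromo-8-methyl-6-methylidene-7-[2-(2-methyl-1,3-dioxolan-2-yl)ethyl]nona-2,8-dienoate | C=C(C)[C@@H](C(=C)CC/C=C(/Br)C(=O)OC)CCC1(C)OCCO1 | intermediate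
12 | 4-methoxybenzyl alcohol | COc1ccc(CO)cc1 | starting material
13 | trichloroethylene | ClC=C(Cl)Cl | starting material
14 | (E)-1,2-dichlorovinyl 4-methoxybenzyl ether | COc1ccc(CO/C(Cl)=C\Cl)cc1 | intermediate
15 | ethynyl 4-methoxybenzyl ether | C#COCc1ccc(OC)cc1 | intermediate
16 | (E)-2-[2-(4-methoxybenzyloxy)ethenyl]-4,4,5,5-tetramethyl-1,3,2-dioxaborolane | COc1ccc(CO/C=C/B2OC(C)(C)C(C)(C)O2)cc1 | intermediate
17 | methyl (2Z,7S)-2-[(E)-2-(4-methoxybenzyloxy)ethenyl]-8-methyl-6-methylidene-7-[2-(2-methyl-1,3-dioxolan-2-yl)ethyl]nona-2,8-dienoate | C=C(C)[C@@H](C(=C)CC/C=C(\C(=O)OC)/C=C/OCc1ccc(OC)cc1)CCC1(C)OCCO1 | intermediate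
18 | methyl (2R,5S,9R,10S)-2-(4-methoxybenzyloxy)-13,13-(ethylenedioxy)-14,15,18-trinorlabda-3,8(17)-dien-19-oate | C=C1CC[C@H]2[C@@](C)(C[C@@H](OCc3ccc(OC)cc3)C=C2C(=O)OC)[C@@H]1CCC1(C)OCCO1 | intermediate
19 | methyl 2-(4-methoxybenzyloxy)-13,13-(ethylenedioxy)-14,15,18-trinorlabd-8(17)-en-19-oate (C4 epimers, other centres as in 18) | C=C1CC[C@H]2[C@@](C)(C[C@@H](OCc3ccc(OC)cc3)CC2C(=O)OC)[C@@H]1CCC1(C)OCCO1 | intermediate
20 | methyl (2R,4R,5S,9R,10S)-2-(4-methoxybenzyloxy)-13,13-(ethylenedioxy)-14,15-dinorlabd-8(17)-en-19-oate | C=C1CC[C@H]2[C@@](C)(C[C@@H](OCc3ccc(OC)cc3)C[C@@]2(C)C(=O)OC)[C@@H]1CCC1(C)OCCO1 | intermediate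
21 | methyl (2R,4R,5S,9R,10S)-2-(4-methoxybenzyloxy)-13-oxo-14,15-dinorlabd-8(17)-en-19-oate | C=C1CC[C@H]2[C@@](C)(C[C@@H](OCc3ccc(OC)cc3)C[C@@]2(C)C(=O)OC)[C@@H]1CCC(C)=O | intermediate
22 | dimethyl (2R,4R,5S,9R,10S,13E)-2-(4-methoxybenzyloxy)labda-8(17),13-diene-15,19-dioate | C=C1CC[C@H]2[C@@](C)(C[C@@H](OCc3ccc(OC)cc3)C[C@@]2(C)C(=O)OC)[C@@H]1CC/C(C)=C/C(=O)OC | intermediate
23 | dimethyl (2R,4R,5S,9R,10S,13E)-2-hydroxylabda-8(17),13-diene-15,19-dioate | C=C1CC[C@H]2[C@@](C)(C[C@@H](O)C[C@@]2(C)C(=O)OC)[C@@H]1CC/C(C)=C/C(=O)OC | intermediate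
24 | (2R,4R,5S,9R,10S,13E)-19-oxo-2,19-epoxylabda-8(17),13-dien-15-oic acid (19,2-lactone acid) | C=C1CC[C@H]2[C@@](C)(C[C@@H]3C[C@@]2(C)C(=O)O3)[C@@H]1CC/C(C)=C/C(=O)O | intermediate
25 | (2R,4R,5S,9R,10S,13E)-2-hydroxylabda-8(17),13-diene-15,19-dioic acid (CNP0086784.5) | C=C1CC[C@H]2[C@@](C)(C[C@@H](O)C[C@@]2(C)C(=O)O)[C@@H]1CC/C(C)=C/C(=O)O | target

Total step count: 17. Longest linear sequence: 14 steps (steps 1–5, 7, 10–17).

Steps most likely to fail

Step 11. The cycloaddition onto the unactivated, 1,1-disubstituted alkene may be too slow at temperatures the dienyl ether tolerates. Crowding at the substituted C2 terminus may also erode the preference for the trans-fused, C11-equatorial fold. The fallback forms the same two bonds and sets out from 11.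
- Suzuki–Miyaura coupling with vinylboronic acid pinacol ester gives the C2-unsubstituted triene F1. Its less hindered diene should undergo the same intramolecular Diels–Alder reaction at lower temperature to the trans-octalin ester F2.
- Deconjugative methylation of its dienolate (LDA/DMPU, MeI) from the face opposite C20 gives the quaternary 2-ene ester F3.
- Iodolactonisation (I2, MeCN) with trans-diaxial opening (Fürst–Plattner rule) delivers the C19 carboxyl oxygen to C2 and gives the iodolactone F4.
- Bu3SnH/AIBN gives the lactone ketal F5, and aqueous acid gives the lactone ketone F6.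
- Horner–Wadsworth–Emmons olefination gives the lactone enoate F7. LiOH as in step 17 saponifies its C15 ester to 24, where the fallback rejoins the route.

Step 8. The benzyl-type ynol ether may be lost by [3,3]-sigmatropic rearrangement to a ketene and oligomerisation during isolation or before hydroboration. The fallback avoids the ynol ether, bypassing steps 8 and 9, and sets out from 11. Suzuki–Miyaura mono-coupling with excess (E)-1,2-bis(pinacolboryl)ethene gives the dienylboronate F8. Copper-promoted oxidative C–O coupling of Chan–Lam type (Cu(OAc)2, Et3N, air) with alcohol 12 proceeds with retention of alkene geometry and comes back to the route at 17.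

Step 17. The lactone relay may not engage, so acyl attack at the neopentyl axial C19 ester may stall and leave this ester uncleaved. The fallback sets out from 23 and cleaves both methyl esters at the O–CH3 bond by SN2 dealkylation (LiI, 2,4,6-collidine, reflux; then cold dilute acid). This needs no access to the hindered carbonyl, makes no new compound, and comes back at 25.

Further compounds
F1 | step 11 | methyl (2Z,7S)-2-ethenyl-8-methyl-6-methylidene-7-[2-(2-methyl-1,3-dioxolan-2-yl)ethyl]nona-2,8-dienoate | C=C(C)[C@@H](C(=C)CC/C=C(\C(=O)OC)C=C)CCC1(C)OCCO1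
F2 | step 11 | methyl (5S,9R,10S)-13,13-(ethylenedioxy)-14,15,18-trinorlabda-3,8(17)-dien-19-oate | C=C1CC[C@H]2[C@@](C)(CCC=C2C(=O)OC)[C@@H]1CCC1(C)OCCO1
F3 | step 11 | methyl 13,13-(ethylenedioxy)-14,15-dinorlabda-2,8(17)-dien-19-oate (axial ester, configuration as in SMILES) | C=C1CC[C@H]2[C@@](C)(CC=C[C@@]2(C)C(=O)OC)[C@@H]1CCC1(C)OCCO1
F4 | step 11 | 13,13-(ethylenedioxy)-3-iodo-14,15-dinorlabd-8(17)-en-19,2-olide (iodine axial, anti to the lactone oxygen) | C=C1CC[C@H]2[C@@](C)(C[C@@H]3[C@H](I)[C@@]2(C)C(=O)O3)[C@@H]1CCC1(C)OCCO1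
F5 | step 11 | 13,13-(ethylenedioxy)-14,15-dinorlabd-8(17)-en-19,2-olide | C=C1CC[C@H]2[C@@](C)(C[C@@H]3C[C@@]2(C)C(=O)O3)[C@@H]1CCC1(C)OCCO1
F6 | step 11 | 13-oxo-14,15-dinorlabd-8(17)-en-19,2-olide | C=C1CC[C@H]2[C@@](C)(C[C@@H]3C[C@@]2(C)C(=O)O3)[C@@H]1CCC(C)=O
F7 | step 11 | methyl (13E)-19-oxo-2,19-epoxylabda-8(17),13-dien-15-oate | C=C1CC[C@H]2[C@@](C)(C[C@@H]3C[C@@]2(C)C(=O)O3)[C@@H]1CC/C(C)=C/C(=O)OC
F8 | step 8 | methyl (2Z,7S)-8-methyl-6-methylidene-7-[2-(2-methyl-1,3-dioxolan-2-yl)ethyl]-2-[(E)-2-(4,4,5,5-tetramethyl-1,3,2-dioxaborolan-2-yl)ethenyl]nona-2,8-dienoate | C=C(C)[C@@H](C(=C)CC/C=C(\C(=O)OC)/C=C/B1OC(C)(C)C(C)(C)O1)CCC1(C)OCCO1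
F0 | step 17 | none | none
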